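**Retrosynthetic overview**
- Target ⇐ the corresponding ring B aldehyde (CH2OH ⇐ CHO). The CHO is kept until the end because it activates ring B for the key step.
- Key disconnection: the diaryl ether C–O bond (ring A oxygen to the ring B carbon next to CHO). It is made by an intramolecular O→O aryl transfer within a depside, with the ring A carboxylate as leaving group.
- Depside ⇐ prenylated benzodioxinone (ring A: acyl donor and mask of the attacking oxygen) + free 2,3-dihydroxy-5-methylbenzaldehyde (ring B).
- Prenylated benzodioxinone ⇐ γ-resorcylic acid acetonide + prenyl bromide. Catechol aldehyde ⇐ 5-methyl-o-vanillin.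
- No ring is built. Both benzene rings are bought intact, and the only ring event is the opening of the dioxinone in the key step.

Assumption: the target has no stereocentre and no E/Z-isomeric alkene (the C=C carries two methyl groups), so it is achiral and there is no enantiomer to select; phenoxide and carboxylate salts present in the flask are drawn as the neutral numbered compounds.

Oxygen labels used below:
- O2 is the oxygen of ring B next to CHO.
- O3 is its neighbour on ring B.
- O6 is the ring A oxygen masked in the acetonide.

**Step 1**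
Reactants: 1 5-hydroxy-2,2-dimethyl-4H-1,3-benzodioxin-4-one; 2 prenyl bromide (1-bromo-3-methylbut-2-ene)
Product: 3 5-hydroxy-2,2-dimethyl-6-(3-methylbut-2-en-1-yl)-4H-1,3-benzodioxin-4-one
Conditions: NaH (1.05 equiv), toluene, 0 °C to rt, 30 min; then 2 (1.1 equiv), rt to 60 °C, 16 h
Reagents that add atoms: prenyl bromide, CC(C)=CCBr
Why: Ortho C-alkylation of a phenoxide with an allylic halide; in a non-polar medium the tight, carbonyl-chelated sodium ion pair reacts at carbon rather than oxygen by SN2 at the primary carbon (so the linear prenyl group results), C6 is the only free ortho position and is also para to the ring oxygen, and no stereocentre is formed.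

**Step 2**
Reactants: 4 2-hydroxy-3-methoxy-5-methylbenzaldehyde
Product: 5 2,3-dihydroxy-5-methylbenzaldehyde
Conditions: BBr3 (2.5 equiv), CH2Cl2, −78 °C to rt, 4 h; ice/H2O
Reagents that add atoms: none
Why: Lewis-acid cleavage of an aryl methyl ether (BBr3 demethylation), the same change as o-vanillin to 2,3-dihydroxybenzaldehyde; the aldehyde and the aryl methyl group survive, and no stereocentre is formed.

**Step 3**
Reactants: 3 5-hydroxy-2,2-dimethyl-6-(3-methylbut-2-en-1-yl)-4H-1,3-benzodioxin-4-one; 5 2,3-dihydroxy-5-methylbenzaldehyde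
Product: 9 2-hydroxy-6-[2-hydroxy-6-(hydroxymethyl)-4-methylphenoxy]-3-(3-methylbut-2-en-1-yl)benzoic acid (target), via O3-depside 6 (not isolated), via O2-depside 7 (not isolated), via aldehyde acid 8 (not isolated)
Conditions: 5 (1.1 equiv), KOt-Bu (1.1 equiv), 4 Å MS, dry DMSO, Ar, rt, 15 min; add 3 (1.0 equiv), rt to 80 °C, Ar sweep to carry off acetone, 12 h; cool to 0 °C, EtOH, NaBH4 (1.5 equiv), 1 h; cold 1 M HCl to pH 3, then NaHCO3/acid extraction
Reagents that add atoms: none
Why: Proposed new method: an acyl-relay Smiles etherification that joins two free phenols with net loss of water and uses the C–OH carbon of an unprotected catechol aldehyde as the aryl electrophile; the monopotassium salt of 5 attacks the flat, sterically open and OH···O=C-activated lactone carbonyl of neutral 3, acetone is expelled and O6 is released as a phenoxide (depside 6); the acyl group then walks reversibly between the vicinal catechol oxygens through a five-membered tetrahedral adduct (6 ⇌ 7), and only in 7 does the acyloxy group sit on the carbon ortho to CHO, so only there can O6 add ipso through a six-membered spiro transition state and push out the carboxylate, which is about six pKa units less basic than any phenoxide present and therefore acts as an irreversible sink that drains the 6/7 equilibrium and fixes the ring B regiochemistry; exactly one negative charge per molecule keeps the neighbouring ring B OH protonated so that it does not switch the ring off, and attack by the other ring A OH (next to prenyl) would give a tetra-ortho-substituted ether and is sterically excluded; the closest known reaction types are the Smiles rearrangement of nitroaryl salicylates and of O-protected formyl- or ester-activated depsides (not shown on a free catechol or fed by an acyl walk) and the alkoxide opening of benzodioxinones; the closing NaBH4 reduction of an aryl aldehyde beside a carboxylate, phenols and a trisubstituted alkene is routine, and no stereocentre is formed.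

**Compound list**
1 | 5-hydroxy-2,2-dimethyl-4H-1,3-benzodioxin-4-one | CC1(C)OC(=O)c2c(O)cccc2O1 | starting material
2 | prenyl bromide (1-bromo-3-methylbut-2-ene) | CC(C)=CCBr | starting material
3 | 5-hydroxy-2,2-dimethyl-6-(3-methylbut-2-en-1-yl)-4H-1,3-benzodioxin-4-one | CC(C)=CCc1ccc2OC(C)(C)OC(=O)c2c1O | intermediate
4 | 2-hydroxy-3-methoxy-5-methylbenzaldehyde | COc1cc(C)cc(C=O)c1O | starting material
5 | 2,3-dihydroxy-5-methylbenzaldehyde | Cc1cc(O)c(O)c(C=O)c1 | intermediate
6 | 3-formyl-2-hydroxy-5-methylphenyl 2,6-dihydroxy-3-(3-methylbut-2-en-1-yl)benzoate (O3-depside, not isolated) | CC(C)=CCc1ccc(O)c(C(=O)Oc2cc(C)cc(C=O)c2O)c1O | intermediate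
7 | 2-formyl-6-hydroxy-4-methylphenyl 2,6-dihydroxy-3-(3-methylbut-2-en-1-yl)benzoate (O2-depside, not isolated) | CC(C)=CCc1ccc(O)c(C(=O)Oc2c(O)cc(C)cc2C=O)c1O | intermediate
8 | 6-(2-formyl-6-hydroxy-4-methylphenoxy)-2-hydroxy-3-(3-methylbut-2-en-1-yl)benzoic acid (not isolated) | CC(C)=CCc1ccc(Oc2c(O)cc(C)cc2C=O)c(C(=O)O)c1O | intermediate
9 | 2-hydroxy-6-[2-hydroxy-6-(hydroxymethyl)-4-methylphenoxy]-3-(3-methylbut-2-en-1-yl)benzoic acid (achiral) | CC(C)=CCc1ccc(Oc2c(O)cc(C)cc2CO)c(C(=O)O)c1O | target

**Step count**
Total steps: 3. Longest linear sequence: 2 (1 → 3 → 9, or 4 → 5 → 9).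

**Steps most likely to fail**

**Step 3 (the new acyl-relay Smiles coupling).**
There are three risks:
- The weakly nucleophilic phenoxide may open the dioxinone too slowly.
- The single ortho CHO may not activate ring B enough, given its OH and CH3 donors. The chelated O2-phenoxide of 6 is then a stable resting state.
- Traces of water may hydrolyse the depsides.

The fallback uses known chemistry only. It replaces the phenolic leaving group by fluoride and makes the ether by an ordinary intermolecular SNAr. It sets out from 3 and comes back to the route at 9. K2CO3 in MeOH at 50 °C opens 3 to methyl 2,6-dihydroxy-3-(3-methylbut-2-en-1-yl)benzoate F1. Separately, commercial 2-fluoro-5-methylphenol F2 is protected with MOMCl and i-Pr2NEt as 1-fluoro-2-(methoxymethoxy)-4-methylbenzene F3. This is lithiated next to fluorine (s-BuLi, THF, −78 °C) and formylated with DMF to give 2-fluoro-3-(methoxymethoxy)-5-methylbenzaldehyde F4. K2CO3 in DMF at 100 °C then joins the unhindered 6-OH of F1 to F4, giving methyl 6-[2-formyl-6-(methoxymethoxy)-4-methylphenoxy]-2-hydroxy-3-(3-methylbut-2-en-1-yl)benzoate F5. NaBH4 in MeOH gives methyl 2-hydroxy-6-[2-(hydroxymethyl)-6-(methoxymethoxy)-4-methylphenoxy]-3-(3-methylbut-2-en-1-yl)benzoate F6. KOH in DMSO/H2O at 80 °C gives 2-hydroxy-6-[2-(hydroxymethyl)-6-(methoxymethoxy)-4-methylphenoxy]-3-(3-methylbut-2-en-1-yl)benzoic acid F7. Brief treatment with 2 M HCl in THF at 40 °C removes the MOM group and delivers 9.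

**Step 1 (direct C-prenylation).**
The risks are competing O-prenylation and double alkylation. Yields for this reaction type are usually only 40–55 %. The fallback changes from direct C-alkylation to O-alkylation followed by a sigmatropic shift. It sets out from 1 and comes back at 3. Compound 1 is treated with tert-butyl 2-methylbut-3-en-2-yl carbonate F8 and Pd(PPh3)4 (3 mol %, a zerovalent palladium catalyst) in THF at 0 °C. This gives the branched ether 2,2-dimethyl-5-[(2-methylbut-3-en-2-yl)oxy]-4H-1,3-benzodioxin-4-one F9. After the palladium is filtered off through silica, an aromatic Claisen rearrangement in toluene at 110 °C moves the group with allylic inversion to C6, the only free ortho carbon, and gives 3.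

**Step 2 (BBr3 demethylation).**
The risks are attack of the boron halide on the aldehyde and air oxidation of the free catechol aldehyde during isolation. The fallback postpones the deprotection to the end of the synthesis. It sets out from 4 and comes back at 9. Compound 4 takes the place of 5 under the step 3 conditions with 3. Its only free OH is O2, so no acyl walk is needed. The sequence passes through 2-formyl-6-methoxy-4-methylphenyl 2,6-dihydroxy-3-(3-methylbut-2-en-1-yl)benzoate F10 and 6-(2-formyl-6-methoxy-4-methylphenoxy)-2-hydroxy-3-(3-methylbut-2-en-1-yl)benzoic acid F11. NaBH4 then gives 2-hydroxy-6-[2-(hydroxymethyl)-6-methoxy-4-methylphenoxy]-3-(3-methylbut-2-en-1-yl)benzoic acid F12. The methyl group is finally removed by SN2 attack of NaSEt in DMF at 130 °C, a basic method that leaves the prenyl alkene alone, to give 9.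

**Further compounds**
F1 | step 3 | methyl 2,6-dihydroxy-3-(3-methylbut-2-en-1-yl)benzoate | CC(C)=CCc1ccc(O)c(C(=O)OC)c1O
F2 | step 3 | 2-fluoro-5-methylphenol | Cc1ccc(F)c(O)c1
F3 | step 3 | 1-fluoro-2-(methoxymethoxy)-4-methylbenzene | COCOc1cc(C)ccc1F
F4 | step 3 | 2-fluoro-3-(methoxymethoxy)-5-methylbenzaldehyde | COCOc1cc(C)cc(C=O)c1F
F5 | step 3 | methyl 6-[2-formyl-6-(methoxymethoxy)-4-methylphenoxy]-2-hydroxy-3-(3-methylbut-2-en-1-yl)benzoate | CC(C)=CCc1ccc(Oc2c(OCOC)cc(C)cc2C=O)c(C(=O)OC)c1O
F6 | step 3 | methyl 2-hydroxy-6-[2-(hydroxymethyl)-6-(methoxymethoxy)-4-methylphenoxy]-3-(3-methylbut-2-en-1-yl)benzoate | CC(C)=CCc1ccc(Oc2c(OCOC)cc(C)cc2CO)c(C(=O)OC)c1O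
F7 | step 3 | 2-hydroxy-6-[2-(hydroxymethyl)-6-(methoxymethoxy)-4-methylphenoxy]-3-(3-methylbut-2-en-1-yl)benzoic acid | CC(C)=CCc1ccc(Oc2c(OCOC)cc(C)cc2CO)c(C(=O)O)c1O
F8 | step 1 | tert-butyl 2-methylbut-3-en-2-yl carbonate | C=CC(C)(C)OC(=O)OC(C)(C)C
F9 | step 1 | 2,2-dimethyl-5-[(2-methylbut-3-en-2-yl)oxy]-4H-1,3-benzodioxin-4-one | C=CC(C)(C)Oc1cccc2OC(C)(C)OC(=O)c12
F10 | step 2 | 2-formyl-6-methoxy-4-methylphenyl 2,6-dihydroxy-3-(3-methylbut-2-en-1-yl)benzoate | CC(C)=CCc1ccc(O)c(C(=O)Oc2c(OC)cc(C)cc2C=O)c1O
F11 | step 2 | 6-(2-formyl-6-methoxy-4-methylphenoxy)-2-hydroxy-3-(3-methylbut-2-en-1-yl)benzoic acid | CC(C)=CCc1ccc(Oc2c(OC)cc(C)cc2C=O)c(C(=O)O)c1O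
F12 | step 2 | 2-hydroxy-6-[2-(hydroxymethyl)-6-methoxy-4-methylphenoxy]-3-(3-methylbut-2-en-1-yl)benzoic acid | CC(C)=CCc1ccc(Oc2c(OC)cc(C)cc2CO)c(C(=O)O)c1O
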